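# Proposed synthesis of 3',3'''-bidaidzein (13)

## The problem

Target 13 is a C2-symmetric dimer of 7,4'-dihydroxyisoflavone. Its two B rings are joined by a C3'–C3''' bond, and each end of that bond lies ortho to a free 4'-hydroxyl and meta to the C1' carbon that carries ring C. The molecule has no stereocenter, and the biaryl axis has only two ortho substituents and rotates freely. Nothing in the target therefore needs stereocontrol, and no stereocenter made on the way has to direct another.

The difficulty is positional. Oxidative coupling of a monomeric phenol cannot guarantee C3'–C3''' coupling over C–O coupling or over-oxidation. Cross-coupling would first need ortho-halogenation and metalation of two hindered, oxygenated partners.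

The four phenols, two of them in an easily oxidised 2,2'-biphenol, and ring C, whose C2 is opened by hydroxide or alkoxide, exclude strongly basic or oxidising late steps. Ring C is therefore best closed last and under acid.

The feature that opens the chosen route is the pattern of ring B: oxygen at C4', the other B ring at the neighbouring C3', and the benzylic carbon (C3 of ring C) at C1', para to oxygen. One oxidation level below the arene this is a cyclohex-2-enone with the carbonyl at C4', a substituent on its α-carbon C3' and another on its γ-carbon C1'. That is the product pattern of a Robinson annulation between an aldehyde and a vinyl ketone. The C3'–C3''' bond then joins the α-carbons of two ketones, so it is the CH2–CH2 bond of a purchasable 1,4-dicarbonyl compound, and both B rings can be built around it.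

## Retrosynthesis

**13 ⇒ 12.** The O1–C2 and C2–C3 bonds of both rings C are cut, removing each C2 as a formyl equivalent. This leaves the bis(2,4-dihydroxyphenyl benzyl ketone) 12.
- Against the neighbouring cut at C3–C1' (3-halochromone plus a biaryl bis-boron reagent): that cut presupposes the biaryl and two cross-couplings. The chosen cut forms the base-sensitive pyranone last, under acid, and without protecting groups.
- 12 has no heterocycle and only classical functional groups.
- The forward step must formylate two benzylic methylenes and close two rings in the presence of six free phenols.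

**12 ⇒ 11.** Four O–CH3 bonds on the two A rings are restored.
- Methyl ethers are needed because free resorcinol hydroxyls would not survive the Friedel–Crafts step cleanly and would protonate the amine catalyst of the annulation.
- Benzyl or silyl ethers would not survive AlCl3.
- The forward step must cleave all four ethers, including the slower para ones, without touching the benzylic ketone.

**11 ⇒ 10.** Both B rings are taken one oxidation level down, one H2 each, to the 2,2'-bi(cyclohex-2-enone) 10.
- This converts the aryl–aryl bond into a single bond between two enone α-carbons, so no phenol coupling or aryl–aryl cross-coupling is needed.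
- The price is two temporary sp3 centers at C1' and C1''', which are erased again on aromatization.
- The forward dehydrogenation must leave the ArC(=O)CH2 unit alone. This points to aerobic palladium catalysis. Iodine in DMSO is avoided because that combination oxidises aryl benzyl ketones to 1,2-diketones.

**10 ⇒ 8 + two molecules of 5 (through 9).** In each ring the C2'=C3' double bond (aldol condensation) and the C1'–C6' bond (Michael addition) are cut.
- This gives octa-1,7-diene-3,6-dione 8 and two molecules of keto aldehyde 5, with the bis-Michael adduct 9 between them.
- The other Robinson polarity (a ketone enolate adding to an enal) would put the central bond between two acceptor carbons and is not available.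
- The chosen polarity puts the central bond in a symmetrical C8 unit and makes the two partners identical.
- A C36 bicyclic compound is reduced to acyclic C8 and C12 pieces.
- The forward reaction must add both aldehydes to both vinyl ketones and then condense each ketone α-methylene with the aldehyde, not with the other ketone.

**5 ⇒ 3 ⇒ 1 + 2.** The aldehyde of 5 is traced to the terminal alkene of pentenone 3 by oxidative cleavage. The aryl–acyl bond of 3 is cut to 1,3-dimethoxybenzene 1 and pent-4-enoyl chloride 2.
- The neighbouring route (acylation with a succinic acid derivative, then selective reduction of the acid in the presence of the ketone) is longer and less selective.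
- The acylation must go para to one methoxyl and ortho to the other, which is the innate preference of 1.

**8 ⇒ 7 ⇒ 6.** The two vinyl–carbonyl bonds are cut to the bis(N-methoxy-N-methylamide) 7, made from succinyl chloride 6.
- The amide stops a vinyl Grignard reagent at the ketone stage.
- The central CH2–CH2 of 6 becomes the C3'–C3''' bond of 13.
- The forward step must release an unstable divinyl diketone without conjugate addition during work-up.

## Roads not taken

**Alternative 1: Diels–Alder benzannulation of both A rings.**
- Cut: C4a–C5 and C8–C8a of each ring A.
- Forward step: the bis(3-aryl-5-bromo-4-pyranone) A2 takes up two molecules of the oxygenated diene A3 across its brominated double bonds. Loss of CH3OH and HBr aromatizes both A rings and gives the 4',4'''-di-O-methyl ether A1, which needs only one demethylation to reach 13.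
- Merits: four C–C bonds and two rings form in one operation. The polarity of A3 fixes the position of the 7-oxygen, and the 7-hydroxyls emerge free.
- Weak points: the double bond of a 4-pyranone is a vinylogous ester with partial aromatic character and is a poor dienophile. Bromine activates it only modestly, and two such cycloadditions must both succeed. A2 also presupposes the biaryl bond and two C3–C1' cross-couplings onto a symmetrical dihalopyranone, each of which must stop at mono-substitution.
- Comparison: this road is more convergent and its endgame is shorter (one deprotection after the key step against three steps here). The chosen plan sets against this that every bond-forming step has precedent on its substrate class, that no halogen or boron handle and no statistical mono-coupling are needed, and that the biaryl problem is removed instead of being moved into the starting material.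

**Alternative 2: Late ketone-directed C–H oxygenation.**
- Cut: the C8a–O1 bonds, as C–H to C–O.
- Forward step: the bis(4-methoxyphenyl benzyl ketone) A5 is oxidised with Pd(OAc)2 and K2S2O8 in CF3CO2H/(CF3CO)2O to the bis(2-hydroxy-4-methoxyphenyl ketone) A4. No ring closes. A4 then needs demethylation and the same one-carbon ring closure as in the chosen plan.
- Merits: A5 comes from commodity aromatics by classical acylation, and ketone-directed ortho-hydroxylation of aryl ketones is a known reaction class.
- Weak points:
  - Each ketone of A5 sits between two arenes. The electron-rich ring B offers ortho C–H bonds through a six-membered palladacycle, while the wanted position on ring A is meta to its methoxyl and not activated.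
  - The methylene between ketone and ring B is doubly activated and faces persulfate in strong acid. Oxidation to the 1,2-diketone or benzylic oxygenation is a real threat, and the step has to succeed twice.
  - The biaryl still has to be supplied.
- Comparison: the early steps of this road are simpler and probably fewer, and that is a real advantage. The endgame is the same as here, so nothing is gained late. The chosen plan sets against it that the oxygen is carried in with 1 and needs no oxidation step, that the benzylic ketone meets only a mild aerobic dehydrogenation, and that the substitution of ring B follows from connectivity, not from directing effects.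

**Alternative 3: Aryne annulation delivering both A rings.**
- Cut: O1–C8a and C4–C4a of both rings C.
- Forward step: CsF releases a chloro-methoxy aryne from the silyl triflate A8. Each enol oxygen of the bis(3-hydroxyacrylate) A7 adds to it, and the resulting aryl anion attacks the neighbouring ester. This gives the 5,5''-dichloro tetra-O-methyl ether A6.
- Merits: both heterocycles and both A rings arrive in one step, and A7 is a simple formylated bis(arylacetate).
- Weak points:
  - The enolate of A7 is ambident. Arynes commonly attack the carbon of β-dicarbonyl compounds and insert into their C–C bond, which would give the wrong skeleton.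
  - The chlorine is there only to steer the addition and must be removed afterwards by two hydrodechlorinations. Four methyl ethers must also be cleaved.
  - A8 is a multi-step speciality reagent needed in excess.
  - A7 again presupposes the biaryl.
- Comparison: this is the most convergent of the four plans, and its longest linear sequence could be shorter. The chosen plan sets against it commodity reagents, no regiocontrol auxiliary to install and remove, and no reliance on O- over C-arylation.

Key step: step 5

## Route

Remark: 9 and 10 should each form as a mixture of the racemic (R,R)/(S,S) pair and the meso (R,S) isomer. The (R,R) isomers are drawn. The mixture is carried on unseparated because both centers become sp2 in step 6. The biaryl axis of 11–13 is assumed to rotate freely.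

Step 1
Reactants: 1 1,3-dimethoxybenzene; 2 pent-4-enoyl chloride
Product: 3 1-(2,4-dimethoxyphenyl)pent-4-en-1-one
Conditions: AlCl3 (1.1 equiv), CH2Cl2, −10 to 0 °C; then ice/dilute HCl
Reagents that add atoms: none
Why: Friedel–Crafts acylation; the acylium ion attacks C4 of 1, para to one methoxyl and ortho to the other (C2 is flanked by both and hindered), and the ketone–AlCl3 complex prevents a second acylation. Low temperature and a short reaction time should keep the terminal alkene and the ortho methoxyl intact.

Step 2
Reactants: 3 1-(2,4-dimethoxyphenyl)pent-4-en-1-one
Product: 5 4-(2,4-dimethoxyphenyl)-4-oxobutanal, via secondary ozonide 4 (not isolated)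
Conditions: O3, CH2Cl2, −78 °C (Sudan red 7B as end-point indicator); then PPh3, −78 °C to rt
Reagents that add atoms: ozone, [O-][O+]=O
Why: Ozonolysis with reductive work-up; cycloaddition, cycloreversion and recombination give ozonide 4, which PPh3 reduces to the aldehyde and formaldehyde. The monosubstituted alkene reacts far faster than the acyl-deactivated arene, and the indicator dye marks the end-point.

Step 3
Reactants: 6 succinyl chloride
Product: 7 N1,N4-dimethoxy-N1,N4-dimethylbutanediamide
Conditions: MeNH(OMe)·HCl (2.2 equiv), pyridine (4.5 equiv), CH2Cl2, 0 °C to rt
Reagents that add atoms: N,O-dimethylhydroxylamine hydrochloride, CNOC.Cl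
Why: Nucleophilic acyl substitution at both acid chloride groups (Weinreb amide formation); the secondary amine cannot close to an imide, so the open bis-amide is the expected product.

Step 4
Reactants: 7 N1,N4-dimethoxy-N1,N4-dimethylbutanediamide
Product: 8 octa-1,7-diene-3,6-dione
Conditions: CH2=CHMgBr (2.6 equiv), THF, −20 to 0 °C; cannulated into cold 2 M HCl/Et2O; BHT added; used at once
Reagents that add atoms: vinylmagnesium bromide, C=C[Mg]Br
Why: Weinreb ketone synthesis; each amide takes up one vinyl nucleophile and the magnesium chelate holds the tetrahedral adduct until work-up, so neither over-addition nor conjugate addition can occur in the flask. The inverse acidic quench keeps the liberated N,O-dimethylhydroxylamine protonated and should prevent its aza-Michael addition to 8.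

Step 5
Reactants: 8 octa-1,7-diene-3,6-dione; 5 4-(2,4-dimethoxyphenyl)-4-oxobutanal (two molecules, 2.4 equiv)
Product: 10 4,4'-bis[2-(2,4-dimethoxyphenyl)-2-oxoethyl]-2,2'-bi(cyclohex-2-en-1-one), via bis-Michael dialdehyde 9 (not isolated)
Conditions: pyrrolidine (0.3 equiv), PhCO2H (0.3 equiv), CH2Cl2, 0 °C to rt (8 added slowly); then 40 °C
Reagents that add atoms: none
Why: Pyrrolidine condenses with the aldehyde of 5, much faster than with its electron-rich aryl ketone, and the enamine adds through its β-carbon to each terminal CH2 of 8 (the C1'–C6' and C1'''–C6''' bonds); hydrolysis returns the catalyst and gives dialdehyde 9. On warming, pyrrolidinium benzoate converts each aldehyde of 9 into an iminium ion, the internal α-methylene of the neighbouring ketone attacks it as its enol or enamine, and loss of the amine gives the C2'=C3' and C2'''=C3''' double bonds. The closest known reaction type is the secondary-amine-catalysed Robinson annulation of aldehydes with alkyl vinyl ketones to 4-substituted cyclohex-2-enones; an α'-substituted vinyl ketone gives a 2-substituted product, and here the 2-substituent of each ring is the other ring. Each of the two rings closes in a 6-(enolexo)-exo-trig aldol on the central bond that is already present, and the competing closures would be four- or seven-membered. The two new stereocenters (C1' and C1''') arise in the Michael steps under an achiral catalyst with no control element, so racemic and meso isomers are expected together; this is accepted because both centers become sp2 in step 6. The selectivity needed is aldol onto the aldehyde and not ketone–ketone aldol of the 1,4-diketone to a cyclopentenone, nor acid-promoted furan formation. It is secured because the buffered amine salt activates only the aldehyde as an iminium ion and neither strong base nor strong acid is present. Excess 5 and slow addition of 8 keep the acceptor dilute, which should limit its polymerisation and drive both ends to react.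

Step 6
Reactants: 10 4,4'-bis[2-(2,4-dimethoxyphenyl)-2-oxoethyl]-2,2'-bi(cyclohex-2-en-1-one)
Product: 11 2,2'-(6,6'-dihydroxy-[1,1'-biphenyl]-3,3'-diyl)bis[1-(2,4-dimethoxyphenyl)ethan-1-one]
Conditions: Pd(OCOCF3)2 (10 mol %), 2-(dimethylamino)pyridine (20 mol %), TsOH·H2O (40 mol %), O2 (1 atm), DMSO, 80 °C
Reagents that add atoms: none
Why: Aerobic palladium-catalysed dehydrogenation of cyclohexenones to phenols; a divalent palladium enolate at C5' undergoes β-hydride elimination toward C6', the 4H-cyclohexa-2,5-dienone tautomerises to the phenol, and O2 reoxidises zerovalent palladium, which removes both temporary stereocenters. The side chain is not at risk: dehydrogenation across CH2–C1' would give only another tautomer of the same phenol, and the aromatized benzylic ketone has no β-hydrogen left.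

Step 7
Reactants: 11 2,2'-(6,6'-dihydroxy-[1,1'-biphenyl]-3,3'-diyl)bis[1-(2,4-dimethoxyphenyl)ethan-1-one]
Product: 12 2,2'-(6,6'-dihydroxy-[1,1'-biphenyl]-3,3'-diyl)bis[1-(2,4-dihydroxyphenyl)ethan-1-one]
Conditions: BBr3 (12 equiv), CH2Cl2, −78 °C to rt; then ice-water
Reagents that add atoms: none
Why: Lewis-acid cleavage of aryl methyl ethers; boron coordinates each ether oxygen and bromide attacks the methyl group in an SN2 step, the methoxyl ortho to the ketone first through its chelate and the para one with the excess at room temperature. The ketones, the benzylic methylene and the biphenol are inert, and the borate esters are hydrolysed on work-up.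

Step 8
Reactants: 12 2,2'-(6,6'-dihydroxy-[1,1'-biphenyl]-3,3'-diyl)bis[1-(2,4-dihydroxyphenyl)ethan-1-one]
Product: 13 3,3'-(6,6'-dihydroxy-[1,1'-biphenyl]-3,3'-diyl)bis(7-hydroxy-4H-chromen-4-one)
Conditions: BF3·OEt2 (12 equiv), DMF, rt to 50 °C; then CH3SO2Cl (6 equiv) in DMF, 80 °C; then H2O, 70 °C
Reagents that add atoms: N,N-dimethylformamide, CN(C)C=O
Why: Standard one-carbon closure of 2-hydroxyphenyl benzyl ketones to isoflavones; BF3 ties each 2-hydroxy ketone into a difluoroboron chelate that enolises toward the benzylic CH2, the iminium salt from DMF and CH3SO2Cl formylates that carbon, and the phenol oxygen closes onto the aminomethylene carbon with loss of Me2NH to give ring C. The acidic medium leaves the other phenols unchanged, so no protecting group is needed.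

## Compound list

1 | 1,3-dimethoxybenzene | COc1cccc(OC)c1 | starting material
2 | pent-4-enoyl chloride | C=CCCC(Cl)=O | starting material
3 | 1-(2,4-dimethoxyphenyl)pent-4-en-1-one | COc1ccc(C(=O)CCC=C)c(OC)c1 | intermediate
4 | 1-(2,4-dimethoxyphenyl)-3-(1,2,4-trioxolan-3-yl)propan-1-one (secondary ozonide, racemic) | COc1ccc(C(=O)CCC2OCOO2)c(OC)c1 | intermediate (not isolated)
5 | 4-(2,4-dimethoxyphenyl)-4-oxobutanal | COc1ccc(C(=O)CCC=O)c(OC)c1 | intermediate
6 | succinyl chloride | O=C(Cl)CCC(Cl)=O | starting material
7 | N1,N4-dimethoxy-N1,N4-dimethylbutanediamide | CON(C)C(=O)CCC(=O)N(C)OC | intermediate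
8 | octa-1,7-diene-3,6-dione | C=CC(=O)CCC(=O)C=C | intermediate
9 | 2,11-bis[2-(2,4-dimethoxyphenyl)-2-oxoethyl]-5,8-dioxododecanedial ((2R,11R) isomer drawn; expected as the racemate together with the meso (2R,11S) isomer) | O=C[C@@H](CC(=O)c1ccc(OC)cc1OC)CCC(=O)CCC(=O)CC[C@H](CC(=O)c1ccc(OC)cc1OC)C=O | intermediate (not isolated)
10 | 4,4'-bis[2-(2,4-dimethoxyphenyl)-2-oxoethyl]-2,2'-bi(cyclohex-2-en-1-one) ((4R,4'R) isomer drawn; expected as the racemate together with the meso (4R,4'S) isomer) | O=C1CC[C@H](CC(=O)c2ccc(OC)cc2OC)C=C1C1=C[C@@H](CC(=O)c2ccc(OC)cc2OC)CCC1=O | intermediate
11 | 2,2'-(6,6'-dihydroxy-[1,1'-biphenyl]-3,3'-diyl)bis[1-(2,4-dimethoxyphenyl)ethan-1-one] | COc1ccc(C(=O)Cc2ccc(O)c(-c3cc(CC(=O)c4ccc(OC)cc4OC)ccc3O)c2)c(OC)c1 | intermediate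
12 | 2,2'-(6,6'-dihydroxy-[1,1'-biphenyl]-3,3'-diyl)bis[1-(2,4-dihydroxyphenyl)ethan-1-one] | O=C(Cc1ccc(O)c(-c2cc(CC(=O)c3ccc(O)cc3O)ccc2O)c1)c1ccc(O)cc1O | intermediate
13 | 3,3'-(6,6'-dihydroxy-[1,1'-biphenyl]-3,3'-diyl)bis(7-hydroxy-4H-chromen-4-one) (3',3'''-bidaidzein, CNP0386002.0) | O=c1c(-c2ccc(O)c(-c3cc(-c4coc5cc(O)ccc5c4=O)ccc3O)c2)coc2cc(O)ccc12 | target

## Step count and risks

Total: 8 steps from 1, 2 and 6. Longest linear sequence: 6 steps (steps 1, 2, 5, 6, 7, 8; the branch through steps 3, 4, 5, 6, 7, 8 is equally long).

**Step 5 (key step).**
- Risk: the cross Michael addition may lose the race to self-aldol condensation of the aldehyde and to amine-initiated oligomerisation of the bis-acceptor. The sequence may also stall after one ring closure, so that the remaining 1,4-diketone unit drifts into ketone–ketone aldol.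
- Fallback (stoichiometric Stork enamine annulation): setting out from 5, condensation with pyrrolidine (K2CO3, toluene, 0 °C) gives the preformed enamine (E)-1-(2,4-dimethoxyphenyl)-4-(pyrrolidin-1-yl)but-3-en-1-one F1. Two equivalents of it are combined with 8 in toluene at 0 °C to rt, where neither free aldehyde nor free secondary amine is present. The adduct is then hydrolysed and cyclised with an AcOH/NaOAc/H2O buffer at 60 °C, which returns to the route at 10.

**Step 4.**
- Risk: conjugate addition of the liberated hydroxylamine or of residual Grignard reagent during the quench, and polymerisation of the divinyl diketone on concentration.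
- Fallback (masked acceptor): setting out from 6, double Friedel–Crafts acylation of ethylene (AlCl3, CH2=CH2, CH2Cl2, 0 °C) should give 1,8-dichlorooctane-3,6-dione F2, a storable bis(β-chloroethyl ketone). Et3N in Et2O at 0 °C eliminates HCl just before use and returns to the route at 8, as a filtered solution for step 5.

**Step 6.**
- Risk: stalling after aromatization of one ring, because the emerging biphenol binds palladium or the catalyst aggregates, and slow over-oxidation at the doubly activated benzylic methylene during prolonged heating.
- Fallback (metal-free, through enol derivatives): setting out from 10, enol acetylation with isopropenyl acetate and catalytic TsOH at reflux acylates conjugated enones far faster than the electron-rich aryl ketones. It should give the bis(dienol acetate) 5,5'-bis[2-(2,4-dimethoxyphenyl)-2-oxoethyl]-[1,1'-bi(cyclohexa-1,5-dien-1-yl)]-2,2'-diyl diacetate F3. These cyclohexadienes are dehydrogenated by DDQ (dioxane, rt) to 5,5'-bis[2-(2,4-dimethoxyphenyl)-2-oxoethyl]-[1,1'-biphenyl]-2,2'-diyl diacetate F4. K2CO3 in CH3OH removes the acetates and returns to the route at 11.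

**Step 8.**
- Risk: incomplete second ring closure and competing C- or O-formylation of the electron-rich resorcinol rings, made worse by poor solubility of the hexaol and its boron chelates.
- Fallback (reordered endgame): setting out from 11, AlCl3 in CH3CN (rt to 50 °C) cleaves only the methoxyls ortho to the ketones, through their chelates. It gives 2,2'-(6,6'-dihydroxy-[1,1'-biphenyl]-3,3'-diyl)bis[1-(2-hydroxy-4-methoxyphenyl)ethan-1-one] F5. The same DMF/BF3·OEt2/CH3SO2Cl closure on this less polar substrate gives 3,3'-(6,6'-dihydroxy-[1,1'-biphenyl]-3,3'-diyl)bis(7-methoxy-4H-chromen-4-one) F6. BBr3 in CH2Cl2 then removes the two 7-O-methyl groups and returns to the route at 13.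

## Further compounds

F1 | step 5 | (E)-1-(2,4-dimethoxyphenyl)-4-(pyrrolidin-1-yl)but-3-en-1-one | COc1ccc(C(=O)C/C=C/N2CCCC2)c(OC)c1
F2 | step 4 | 1,8-dichlorooctane-3,6-dione | ClCCC(=O)CCC(=O)CCCl
F3 | step 6 | 5,5'-bis[2-(2,4-dimethoxyphenyl)-2-oxoethyl]-[1,1'-bi(cyclohexa-1,5-dien-1-yl)]-2,2'-diyl diacetate | CC(=O)OC1=C(C=C(CC(=O)c2ccc(OC)cc2OC)CC1)C1=C(OC(C)=O)CCC(CC(=O)c2ccc(OC)cc2OC)=C1
F4 | step 6 | 5,5'-bis[2-(2,4-dimethoxyphenyl)-2-oxoethyl]-[1,1'-biphenyl]-2,2'-diyl diacetate | CC(=O)Oc1ccc(CC(=O)c2ccc(OC)cc2OC)cc1-c1cc(CC(=O)c2ccc(OC)cc2OC)ccc1OC(C)=O
F5 | step 8 | 2,2'-(6,6'-dihydroxy-[1,1'-biphenyl]-3,3'-diyl)bis[1-(2-hydroxy-4-methoxyphenyl)ethan-1-one] | COc1ccc(C(=O)Cc2ccc(O)c(-c3cc(CC(=O)c4ccc(OC)cc4O)ccc3O)c2)c(O)c1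
F6 | step 8 | 3,3'-(6,6'-dihydroxy-[1,1'-biphenyl]-3,3'-diyl)bis(7-methoxy-4H-chromen-4-one) | COc1ccc2c(c1)occ(-c1ccc(O)c(-c3cc(-c4coc5cc(OC)ccc5c4=O)ccc3O)c1)c2=O
A1 | alternative 1 | 3,3'-(6,6'-dimethoxy-[1,1'-biphenyl]-3,3'-diyl)bis(7-hydroxy-4H-chromen-4-one) | O=c1c(-c2ccc(OC)c(-c3cc(-c4coc5cc(O)ccc5c4=O)ccc3OC)c2)coc2cc(O)ccc12
A2 | alternative 1 | 3,3'-(6,6'-dimethoxy-[1,1'-biphenyl]-3,3'-diyl)bis(5-bromo-4H-pyran-4-one) | COc1ccc(cc1-c1cc(ccc1OC)-c1cocc(Br)c1=O)-c1cocc(Br)c1=O
A3 | alternative 1 | (E)-1-methoxy-3-(trimethylsilyloxy)buta-1,3-diene | CO/C=C/C(=C)O[Si](C)(C)C
A4 | alternative 2 | 2,2'-(6,6'-dimethoxy-[1,1'-biphenyl]-3,3'-diyl)bis[1-(2-hydroxy-4-methoxyphenyl)ethan-1-one] | COc1ccc(c(O)c1)C(=O)Cc1ccc(OC)c(c1)-c1cc(CC(=O)c2ccc(OC)cc2O)ccc1OC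
A5 | alternative 2 | 2,2'-(6,6'-dimethoxy-[1,1'-biphenyl]-3,3'-diyl)bis[1-(4-methoxyphenyl)ethan-1-one] | COc1ccc(cc1)C(=O)Cc1ccc(OC)c(c1)-c1cc(CC(=O)c2ccc(OC)cc2)ccc1OC
A6 | alternative 3 | 3,3'-(6,6'-dimethoxy-[1,1'-biphenyl]-3,3'-diyl)bis(5-chloro-7-methoxy-4H-chromen-4-one) | O=c1c(-c2ccc(OC)c(-c3cc(-c4coc5cc(OC)cc(Cl)c5c4=O)ccc3OC)c2)coc2cc(OC)cc(Cl)c12
A7 | alternative 3 | dimethyl 2,2'-(6,6'-dimethoxy-[1,1'-biphenyl]-3,3'-diyl)bis(3-hydroxyprop-2-enoate) | COC(=O)C(=CO)c1ccc(OC)c(c1)-c1cc(ccc1OC)C(=CO)C(=O)OC
A8 | alternative 3 | 2-chloro-4-methoxy-6-(trimethylsilyl)phenyl trifluoromethanesulfonate | COc1cc(Cl)c(OS(=O)(=O)C(F)(F)F)c([Si](C)(C)C)c1
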